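**Plan**

- Retrosynthesis: the first cut is the C15=C15' double bond at the centre of the C9–C9' heptaene. It lies between two unlike C20 arms (ring A carrying the C7≡C8 alkyne, ring B carrying the C7'H2–C8'H2 link), and cutting it leaves an allylic CH2 on each arm, so both arms can be hung on one SO2 group.
- Further cuts: the two S–C bonds (a C20 allylic sulfinate plus a C20 allylic acetate), then C11=C12 and C11'=C12' (C15 aldehyde plus C5 phosphonate), then C6–C7 and C6'–C7' back to one ring enol triflate.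
- Forward: no ring is built. The six-membered ring comes from ketoisophorone and is turned into the triflate. The triflate is coupled with a C6 enynol (ring A arm) or with a C4 alkylzinc followed by methylalumination (ring B arm). Each arm is grown to C20, the arms are joined through sulfur, SO2 is extruded, and the silyl ethers are removed.
- Stereochemistry: C3 and C3' (both R) come from one enzymatic ene-reduction of ketoisophorone, whose methyl-bearing centre then steers the ketone reduction. Alkene geometry comes from the E-enynol, syn-carboalumination, E-selective Horner–Wadsworth–Emmons reactions and the E-selective, thermally corrected extrusion.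

Key step: step 19

Remarks: positions are cited by carotenoid numbering (C1–C20 on the ring A half, primed on the ring B half). TBS = tert-butyldimethylsilyl. In names, "TBSO-ring" = (4R)-4-[(tert-butyldimethylsilyl)oxy]-2,6,6-trimethylcyclohex-1-en-1-yl. Assumption: the ene-reductase OYE2 and glucose dehydrogenase are taken as available enzyme preparations, and the C5 phosphonate is used as the commercial, mainly 2E, material.

**Route**

Step 1
Reactants: 1 ketoisophorone (2,6,6-trimethylcyclohex-2-ene-1,4-dione)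
Product: 2 (6R)-2,2,6-trimethylcyclohexane-1,4-dione ((R)-levodione)
Conditions: ene-reductase OYE2, NADP+ (cat.), glucose dehydrogenase, D-glucose, phosphate buffer pH 7, 30 °C
Reagents that add atoms: none
Why: Enzymatic ene-reduction of the enedione C=C, for which ketoisophorone is a standard substrate, should deliver hydride and proton so that the methyl-bearing carbon becomes R under control of the enzyme active site.

Step 2
Reactants: 2 (6R)-2,2,6-trimethylcyclohexane-1,4-dione
Product: 3 (4R,6R)-4-hydroxy-2,2,6-trimethylcyclohexan-1-one (trans-actinol)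
Conditions: H2, Raney Ni, MeOH, rt; recrystallisation
Reagents that add atoms: none
Why: Heterogeneous ketone hydrogenation should touch only the unhindered C4 carbonyl and add hydrogen from the face away from the axial C2 methyl, so that the hydroxyl ends axial and trans to the equatorial C6 methyl (4R), the minor cis isomer being removed by crystallisation.

Step 3
Reactants: 3 (4R,6R)-4-hydroxy-2,2,6-trimethylcyclohexan-1-one
Product: 4 (4R,6R)-4-[(tert-butyldimethylsilyl)oxy]-2,2,6-trimethylcyclohexan-1-one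
Conditions: TBSCl, imidazole, DMF, rt
Reagents that add atoms: tert-butyldimethylsilyl chloride, CC(C)(C)[Si](C)(C)Cl
Why: Imidazole-promoted silylation of a secondary alcohol is routine and leaves the hindered ketone and both stereocentres untouched.

Step 4
Reactants: 4 (4R,6R)-4-[(tert-butyldimethylsilyl)oxy]-2,2,6-trimethylcyclohexan-1-one
Product: 5 (4R)-4-[(tert-butyldimethylsilyl)oxy]-2,6,6-trimethylcyclohex-1-en-1-yl trifluoromethanesulfonate
Conditions: LiN(i-Pr)2, THF, −78 °C → 0 °C; PhNTf2, −78 °C → rt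
Reagents that add atoms: N-phenylbis(trifluoromethanesulfonimide), O=S(=O)(N(c1ccccc1)S(=O)(=O)C(F)(F)F)C(F)(F)F
Why: Enol triflate formation is regiochemically unambiguous because only C6 carries an alpha hydrogen, so a single tetrasubstituted enolate is O-sulfonylated, which erases the C6 centre and leaves the carbinol centre (R) untouched.

Step 5
Reactants: 5 ring enol triflate, 6 (2E)-3-methylpent-2-en-4-yn-1-ol
Product: 7 (2E)-5-(TBSO-ring)-3-methylpent-2-en-4-yn-1-ol
Conditions: Pd(PPh3)4 (5 mol%), CuI (10 mol%), Et3N, DMF, 50 °C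
Reagents that add atoms: none
Why: Sonogashira coupling of an alkenyl triflate with a terminal alkyne forms the C6–C7 bond, the slim alkyne partner tolerates the two flanking ring substituents, and the E geometry of the enynol is carried through unchanged.

Step 6
Reactants: 7 (2E)-5-(TBSO-ring)-3-methylpent-2-en-4-yn-1-ol
Product: 8 (2E)-5-(TBSO-ring)-3-methylpent-2-en-4-ynal
Conditions: MnO2, CH2Cl2, rt
Reagents that add atoms: none
Why: MnO2 oxidises allylic alcohols selectively to enals under neutral conditions without touching the silyl ether, the alkyne or the alkene geometry.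

Step 7
Reactants: 8 (2E)-5-(TBSO-ring)-3-methylpent-2-en-4-ynal, 9 ethyl (2E)-4-(diethoxyphosphoryl)-3-methylbut-2-enoate
Product: 10 ethyl (2E,4E,6E)-9-(TBSO-ring)-3,7-dimethylnona-2,4,6-trien-8-ynoate
Conditions: LiN(SiMe3)2, THF/DMPU, −78 °C → 0 °C
Reagents that add atoms: none
Why: The Horner–Wadsworth–Emmons reaction of the stabilised C5 phosphonate anion with an enal should form C11=C12 as the E alkene and keep C13=C14 mainly E, any minor 2Z ester being removed by chromatography.

Step 8
Reactants: 10 ethyl (2E,4E,6E)-9-(TBSO-ring)-3,7-dimethylnona-2,4,6-trien-8-ynoate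
Product: 11 (2E,4E,6E)-9-(TBSO-ring)-3,7-dimethylnona-2,4,6-trien-8-yn-1-ol
Conditions: i-Bu2AlH, CH2Cl2, −78 °C
Reagents that add atoms: none
Why: 1,2-Reduction of a conjugated ester by the aluminium hydride gives the allylic alcohol without conjugate reduction or attack on the silyl ether.

Step 9
Reactants: 11 (2E,4E,6E)-9-(TBSO-ring)-3,7-dimethylnona-2,4,6-trien-8-yn-1-ol
Product: 12 (2E,4E,6E)-9-(TBSO-ring)-3,7-dimethylnona-2,4,6-trien-8-yn-1-yl acetate
Conditions: Ac2O, Et3N, DMAP (cat.), CH2Cl2, 0 °C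
Reagents that add atoms: acetic anhydride, CC(=O)OC(C)=O
Why: Base-mediated acetylation of a primary allylic alcohol is mild enough for the polyenyne and provides the leaving group for allylic substitution.

Step 10
Reactants: 12 (2E,4E,6E)-9-(TBSO-ring)-3,7-dimethylnona-2,4,6-trien-8-yn-1-yl acetate, 13 sodium 3-methoxy-3-oxopropane-1-sulfinate
Product: 14 methyl 3-{[(2E,4E,6E)-9-(TBSO-ring)-3,7-dimethylnona-2,4,6-trien-8-yn-1-yl]sulfonyl}propanoate
Conditions: Pd(PPh3)4 (5 mol%), THF/DMSO, rt
Reagents that add atoms: none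
Why: Tsuji–Trost allylic sulfonylation by a sulfinate salt is reversible, so the sulfur should settle on the terminal carbon C15, where the tetraenyne conjugation and the E geometry are kept, and the sulfonylpropanoate serves as a masked sulfinate.

Step 11
Reactants: 5 ring enol triflate, 15 (4-bromobut-1-yn-1-yl)trimethylsilane
Product: 17 tert-butyldimethyl({(1R)-3,5,5-trimethyl-4-[4-(trimethylsilyl)but-3-yn-1-yl]cyclohex-3-en-1-yl}oxy)silane, via alkylzinc bromide 16 (not isolated)
Conditions: 15, Zn dust, LiCl, THF, 50 °C; then 5, Pd(dppf)Cl2 (5 mol%), THF/NMP, 60 °C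
Reagents that add atoms: none
Why: LiCl-assisted zinc insertion gives a primary alkylzinc without beta-leaving group, and its Negishi sp3–sp2 coupling with the alkenyl triflate forms the C6'–C7' bond with the C7'H2–C8'H2 link already saturated.

Step 12
Reactants: 17 silylated alkyne
Product: 18 {[(1R)-4-(but-3-yn-1-yl)-3,5,5-trimethylcyclohex-3-en-1-yl]oxy}(tert-butyl)dimethylsilane
Conditions: K2CO3, MeOH, rt
Reagents that add atoms: none
Why: Methanolysis removes the alkynyl trimethylsilyl group selectively, since the secondary silyl ether is inert to carbonate in methanol.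

Step 13
Reactants: 18 terminal alkyne
Product: 21 (2E)-5-(TBSO-ring)-3-methylpent-2-en-1-ol, via alkenylalane 19 (not isolated), via lithium alanate 20 (not isolated)
Conditions: Me3Al, Cp2ZrCl2 (25 mol%), CH2Cl2, 0 °C → rt; evaporate; n-BuLi, THF, −78 °C; (CH2O)n, −78 °C → rt
Reagents that add atoms: trimethylaluminium, C[Al](C)C; formaldehyde (as paraformaldehyde), C=O
Why: Zirconium-catalysed Negishi carboalumination adds methyl and aluminium syn across the terminal alkyne with methyl at the inner carbon, and hydroxymethylation of the derived alanate with retention gives the C9'=C10' alkene as the E isomer only.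

Step 14
Reactants: 21 (2E)-5-(TBSO-ring)-3-methylpent-2-en-1-ol
Product: 22 (2E)-5-(TBSO-ring)-3-methylpent-2-enal
Conditions: MnO2, CH2Cl2, rt
Reagents that add atoms: none
Why: Allylic oxidation with MnO2, as in step 6, gives the enal without isomerising the trisubstituted alkene.

Step 15
Reactants: 22 (2E)-5-(TBSO-ring)-3-methylpent-2-enal, 9 ethyl (2E)-4-(diethoxyphosphoryl)-3-methylbut-2-enoate
Product: 23 ethyl (2E,4E,6E)-9-(TBSO-ring)-3,7-dimethylnona-2,4,6-trienoate
Conditions: LiN(SiMe3)2, THF/DMPU, −78 °C → 0 °C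
Reagents that add atoms: none
Why: The same Horner–Wadsworth–Emmons extension as in step 7 should form C11'=C12' as the E alkene, with minor 2Z ester removed by chromatography.

Step 16
Reactants: 23 ethyl (2E,4E,6E)-9-(TBSO-ring)-3,7-dimethylnona-2,4,6-trienoate
Product: 24 (2E,4E,6E)-9-(TBSO-ring)-3,7-dimethylnona-2,4,6-trien-1-ol
Conditions: i-Bu2AlH, CH2Cl2, −78 °C
Reagents that add atoms: none
Why: 1,2-Reduction of the trienoate to the allylic alcohol proceeds as in step 8.

Step 17
Reactants: 24 (2E,4E,6E)-9-(TBSO-ring)-3,7-dimethylnona-2,4,6-trien-1-ol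
Product: 25 (2E,4E,6E)-9-(TBSO-ring)-3,7-dimethylnona-2,4,6-trien-1-yl acetate
Conditions: Ac2O, Et3N, DMAP (cat.), CH2Cl2, 0 °C
Reagents that add atoms: acetic anhydride, CC(=O)OC(C)=O
Why: Acetylation as in step 9 gives the second allylic electrophile.

Step 18
Reactants: 14 ring A sulfonylpropanoate, 25 ring B allylic acetate
Product: 27 (2E,4E,6E)-9-(TBSO-ring)-3,7-dimethylnona-2,4,6-trien-8-yn-1-yl (2E,4E,6E)-9-(TBSO-ring)-3,7-dimethylnona-2,4,6-trien-1-yl sulfone, via sodium sulfinate 26 (not isolated)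
Conditions: 14, NaOMe (1.05 equiv), THF/MeOH, 0 °C → rt, evaporate; then 25, Pd(PPh3)4 (5 mol%), THF/DMSO, rt
Reagents that add atoms: none
Why: Methoxide triggers a retro-Michael (E1cB) release of the allylic sulfinate from the sulfonylpropanoate, and Tsuji–Trost S-allylation of this soft nucleophile by the second acetate joins the two unlike C20 arms at sulfur without any oxidation step in the presence of the polyenes.

Step 19
Reactants: 27 bis(allylic) sulfone
Product: 31 (3R,3'R)-3,3'-bis[(tert-butyldimethylsilyl)oxy]-7,8-didehydro-7',8'-dihydro-beta,beta-carotene (all-E), via bromo sulfone 28 (not isolated), via thiirane dioxide 29 (not isolated), via 15Z isomer 30 (not isolated)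
Conditions: C2Br2Cl4, KOH/Al2O3, t-BuOH/THF, 0 °C → rt; then crude in heptane, 70 °C, dark
Reagents that add atoms: none
Why: The supported hydroxide deprotonates one alpha carbon of 27 (both are allylic to a tetraene), the carbanion takes positive bromine from C2Br2Cl4 to give 28 (drawn brominated at C15), and the C15' carbanion then displaces bromide to form the thiirane 1,1-dioxide 29, which loses SO2 cheletropically and leaves the C15–C15' sigma and pi bonds. This is the in situ Ramberg–Bäcklund rearrangement with a carbene-free bromine donor, a reaction type precedented for bis(allylic) sulfones giving conjugated trienes and carotenoid-type polyenes. The only ring closed is the transient three-membered episulfone, formed 3-exo-tet and opened again, so no ring survives in 31. No stereocentre is created in the product; the two episulfone carbons are epimerisable under the base and should settle as the trans-episulfone, which gives the E alkene stereospecifically. The step needs halogenation and closure at the two alpha carbons and not at vinylogous positions, which the sulfonyl group secures because the charge, the bromine and the leaving group are all held on the carbons bonded to sulfur, while closure elsewhere would break the conjugation. Any 15Z isomer 30 should relax to 15E on gentle warming, the central disubstituted bond being the most labile of the chain, and iodine catalysis is avoided because it could let the 9E bond next to the alkyne drift to 9Z.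

Step 20
Reactants: 31 all-E bis-TBS ether
Product: 32 (3R,3'R)-7,8-didehydro-7',8'-dihydro-beta,beta-carotene-3,3'-diol (all-E; CNP0178054.1)
Conditions: Bu4NF, THF, 0 °C → rt, dark
Reagents that add atoms: none
Why: Fluoride-induced cleavage of the two secondary silyl ethers is routine for carotenols and touches neither the polyenyne nor the carbinol configuration.

**Compound list**

1 | ketoisophorone (2,6,6-trimethylcyclohex-2-ene-1,4-dione) | CC1=CC(=O)CC(C)(C)C1=O | starting material
2 | (6R)-2,2,6-trimethylcyclohexane-1,4-dione | C[C@@H]1CC(=O)CC(C)(C)C1=O | intermediate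
3 | (4R,6R)-4-hydroxy-2,2,6-trimethylcyclohexan-1-one | C[C@@H]1C[C@@H](O)CC(C)(C)C1=O | intermediate
4 | (4R,6R)-4-[(tert-butyldimethylsilyl)oxy]-2,2,6-trimethylcyclohexan-1-one | C[C@@H]1C[C@@H](O[Si](C)(C)C(C)(C)C)CC(C)(C)C1=O | intermediate
5 | (4R)-4-[(tert-butyldimethylsilyl)oxy]-2,6,6-trimethylcyclohex-1-en-1-yl trifluoromethanesulfonate | CC1=C(OS(=O)(=O)C(F)(F)F)C(C)(C)C[C@H](O[Si](C)(C)C(C)(C)C)C1 | intermediate
6 | (2E)-3-methylpent-2-en-4-yn-1-ol | C#C/C(C)=C/CO | starting material
7 | (2E)-5-(TBSO-ring)-3-methylpent-2-en-4-yn-1-ol | CC1=C(C#C/C(C)=C/CO)C(C)(C)C[C@H](O[Si](C)(C)C(C)(C)C)C1 | intermediate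
8 | (2E)-5-(TBSO-ring)-3-methylpent-2-en-4-ynal | CC1=C(C#C/C(C)=C/C=O)C(C)(C)C[C@H](O[Si](C)(C)C(C)(C)C)C1 | intermediate
9 | ethyl (2E)-4-(diethoxyphosphoryl)-3-methylbut-2-enoate | CCOC(=O)/C=C(\C)CP(=O)(OCC)OCC | starting material
10 | ethyl (2E,4E,6E)-9-(TBSO-ring)-3,7-dimethylnona-2,4,6-trien-8-ynoate | CC1=C(C#C/C(C)=C/C=C/C(C)=C/C(=O)OCC)C(C)(C)C[C@H](O[Si](C)(C)C(C)(C)C)C1 | intermediate
11 | (2E,4E,6E)-9-(TBSO-ring)-3,7-dimethylnona-2,4,6-trien-8-yn-1-ol | CC1=C(C#C/C(C)=C/C=C/C(C)=C/CO)C(C)(C)C[C@H](O[Si](C)(C)C(C)(C)C)C1 | intermediate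
12 | (2E,4E,6E)-9-(TBSO-ring)-3,7-dimethylnona-2,4,6-trien-8-yn-1-yl acetate | CC1=C(C#C/C(C)=C/C=C/C(C)=C/COC(C)=O)C(C)(C)C[C@H](O[Si](C)(C)C(C)(C)C)C1 | intermediate
13 | sodium 3-methoxy-3-oxopropane-1-sulfinate | COC(=O)CCS(=O)[O-].[Na+] | starting material
14 | methyl 3-{[(2E,4E,6E)-9-(TBSO-ring)-3,7-dimethylnona-2,4,6-trien-8-yn-1-yl]sulfonyl}propanoate | CC1=C(C#C/C(C)=C/C=C/C(C)=C/CS(=O)(=O)CCC(=O)OC)C(C)(C)C[C@H](O[Si](C)(C)C(C)(C)C)C1 | intermediate
15 | (4-bromobut-1-yn-1-yl)trimethylsilane | C[Si](C)(C)C#CCCBr | starting material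
16 | [4-(trimethylsilyl)but-3-yn-1-yl]zinc bromide | C[Si](C)(C)C#CCC[Zn]Br | intermediate
17 | tert-butyldimethyl({(1R)-3,5,5-trimethyl-4-[4-(trimethylsilyl)but-3-yn-1-yl]cyclohex-3-en-1-yl}oxy)silane | CC1=C(CCC#C[Si](C)(C)C)C(C)(C)C[C@H](O[Si](C)(C)C(C)(C)C)C1 | intermediate
18 | {[(1R)-4-(but-3-yn-1-yl)-3,5,5-trimethylcyclohex-3-en-1-yl]oxy}(tert-butyl)dimethylsilane | CC1=C(CCC#C)C(C)(C)C[C@H](O[Si](C)(C)C(C)(C)C)C1 | intermediate
19 | [(1E)-4-(TBSO-ring)-2-methylbut-1-en-1-yl]dimethylalane | CC1=C(CC/C(C)=C/[Al](C)C)C(C)(C)C[C@H](O[Si](C)(C)C(C)(C)C)C1 | intermediate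
20 | lithium butyl[(1E)-4-(TBSO-ring)-2-methylbut-1-en-1-yl]dimethylalanate | CC1=C(CC/C(C)=C/[Al-](C)(C)CCCC)C(C)(C)C[C@H](O[Si](C)(C)C(C)(C)C)C1.[Li+] | intermediate
21 | (2E)-5-(TBSO-ring)-3-methylpent-2-en-1-ol | CC1=C(CC/C(C)=C/CO)C(C)(C)C[C@H](O[Si](C)(C)C(C)(C)C)C1 | intermediate
22 | (2E)-5-(TBSO-ring)-3-methylpent-2-enal | CC1=C(CC/C(C)=C/C=O)C(C)(C)C[C@H](O[Si](C)(C)C(C)(C)C)C1 | intermediate
23 | ethyl (2E,4E,6E)-9-(TBSO-ring)-3,7-dimethylnona-2,4,6-trienoate | CC1=C(CC/C(C)=C/C=C/C(C)=C/C(=O)OCC)C(C)(C)C[C@H](O[Si](C)(C)C(C)(C)C)C1 | intermediate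
24 | (2E,4E,6E)-9-(TBSO-ring)-3,7-dimethylnona-2,4,6-trien-1-ol | CC1=C(CC/C(C)=C/C=C/C(C)=C/CO)C(C)(C)C[C@H](O[Si](C)(C)C(C)(C)C)C1 | intermediate
25 | (2E,4E,6E)-9-(TBSO-ring)-3,7-dimethylnona-2,4,6-trien-1-yl acetate | CC1=C(CC/C(C)=C/C=C/C(C)=C/COC(C)=O)C(C)(C)C[C@H](O[Si](C)(C)C(C)(C)C)C1 | intermediate
26 | sodium (2E,4E,6E)-9-(TBSO-ring)-3,7-dimethylnona-2,4,6-trien-8-yne-1-sulfinate | CC1=C(C#C/C(C)=C/C=C/C(C)=C/CS(=O)[O-])C(C)(C)C[C@H](O[Si](C)(C)C(C)(C)C)C1.[Na+] | intermediate
27 | unsymmetrical bis(C20-allyl) sulfone, 3,3'-bis-TBS ether (C15–SO2–C15') | CC1=C(C#C/C(C)=C/C=C/C(C)=C/CS(=O)(=O)C/C=C(C)/C=C/C=C(\C)CCC2=C(C)C[C@@H](O[Si](C)(C)C(C)(C)C)CC2(C)C)C(C)(C)C[C@H](O[Si](C)(C)C(C)(C)C)C1 | intermediate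
28 | alpha-bromo sulfone (27 brominated at C15; both C15 epimers, centre left open) | CC1=C(C#C/C(C)=C/C=C/C(C)=C/C(Br)S(=O)(=O)C/C=C(C)/C=C/C=C(\C)CCC2=C(C)C[C@@H](O[Si](C)(C)C(C)(C)C)CC2(C)C)C(C)(C)C[C@H](O[Si](C)(C)C(C)(C)C)C1 | intermediate
29 | 2,3-disubstituted thiirane 1,1-dioxide spanning C15 and C15' (ring carbons epimerisable under the base, left open) | CC1=C(C#C/C(C)=C/C=C/C(C)=C/C3C(/C=C(C)/C=C/C=C(\C)CCC2=C(C)C[C@@H](O[Si](C)(C)C(C)(C)C)CC2(C)C)S3(=O)=O)C(C)(C)C[C@H](O[Si](C)(C)C(C)(C)C)C1 | intermediate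
30 | 15Z isomer of 31 | CC1=C(C#C/C(C)=C/C=C/C(C)=C/C=C\C=C(C)\C=C\C=C(/C)CCC2=C(C)C[C@@H](O[Si](C)(C)C(C)(C)C)CC2(C)C)C(C)(C)C[C@H](O[Si](C)(C)C(C)(C)C)C1 | intermediate
31 | (3R,3'R)-3,3'-bis[(tert-butyldimethylsilyl)oxy]-7,8-didehydro-7',8'-dihydro-beta,beta-carotene (all-E) | CC1=C(C#C/C(C)=C/C=C/C(C)=C/C=C/C=C(C)/C=C/C=C(\C)CCC2=C(C)C[C@@H](O[Si](C)(C)C(C)(C)C)CC2(C)C)C(C)(C)C[C@H](O[Si](C)(C)C(C)(C)C)C1 | intermediate
32 | (3R,3'R)-7,8-didehydro-7',8'-dihydro-beta,beta-carotene-3,3'-diol (all-E) | CC1=C(C#C/C(C)=C/C=C/C(C)=C/C=C/C=C(C)/C=C/C=C(\C)CCC2=C(C)C[C@@H](O)CC2(C)C)C(C)(C)C[C@H](O)C1 | target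

**Totals and risks**

Total step count: 20. Longest linear sequence: 14 steps (steps 1–4, 11–17, 18–20).

Steps most likely to fail:

1. Step 19. The delocalised polyenyl sulfonyl carbanion could be brominated or could close at a vinylogous carbon, could be brominated twice, or could be reprotonated at a remote carbon so that double bonds move out of conjugation. Fallback: the C15=C15' bond would be made by a Wittig olefination of the same halves, setting out from alcohols 11 and 24 and returning at 31. Alcohol 11 would be converted (CBr4, PPh3, 2,6-lutidine, CH2Cl2, −30 °C) into the ring A allylic bromide F1, which with PPh3 in toluene would give the triphenylphosphonium bromide F2. Alcohol 24 would be oxidised (MnO2, CH2Cl2) to the ring B C20 aldehyde F3. Ylide formation from F2 (NaOMe, CH2Cl2/MeOH, 0 °C) in the presence of F3, followed by the same warming in heptane, should give 31.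

2. Step 18. Under zerovalent palladium the product sulfone could re-ionise at either allylic C–S bond, so that allyl and sulfinate partners exchange and the two halves scramble into symmetrical sulfones. The unmasking could also suffer from conjugate re-addition of the sulfinate or of the C15 carbanion to the liberated acrylate. Fallback: both S–C bonds would be made by thiolate substitution and sulfur oxidised last, setting out from 11 and 24 and returning at 27. Mitsunobu reaction of 11 (PPh3, DIAD, AcSH, THF, 0 °C) would give the thioacetate F4. Alcohol 24 would give (CBr4, PPh3, 2,6-lutidine, CH2Cl2, −30 °C) the ring B allylic bromide F5. Methanolysis of F4 in the presence of F5 (K2CO3, degassed MeOH/THF, 0 °C) would give the unsymmetrical diallyl sulfide F6. Chemoselective sulfur oxidation (H2O2, (NH4)6Mo7O24 cat., EtOH/THF, 0 °C) would then give 27.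

3. Step 11. Oxidative addition and transmetalation at the tetrasubstituted, doubly flanked triflate could be slow, so that reduction of the triflate or homocoupling of the zinc reagent takes over. Fallback: the saturated link would be made by conjugate reduction of a dienone, setting out from 5 and returning at 18. Stille coupling of 5 with (E)-4-(tributylstannyl)but-3-en-2-one (Pd2(dba)3, AsPh3, LiCl, NMP, 50 °C) would give the silylated 3-hydroxy-beta-ionone F7. 1,4-Reduction with [(Ph3P)CuH]6 in wet benzene would give the 7,8-dihydro ketone F8. Kinetic enolisation at the methyl group and phosphorylation (LiN(i-Pr)2, ClP(O)(OEt)2, THF, −78 °C) would give the enol phosphate F9, and elimination with further LiN(i-Pr)2 (−78 °C → rt, then water) would give alkyne 18.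

**Further compounds**

F1 | step 19 | (2E,4E,6E)-9-(TBSO-ring)-3,7-dimethylnona-2,4,6-trien-8-yn-1-yl bromide | CC1=C(C#C/C(C)=C/C=C/C(C)=C/CBr)C(C)(C)C[C@H](O[Si](C)(C)C(C)(C)C)C1
F2 | step 19 | [(2E,4E,6E)-9-(TBSO-ring)-3,7-dimethylnona-2,4,6-trien-8-yn-1-yl]triphenylphosphonium bromide | CC1=C(C#C/C(C)=C/C=C/C(C)=C/C[P+](c2ccccc2)(c2ccccc2)c2ccccc2)C(C)(C)C[C@H](O[Si](C)(C)C(C)(C)C)C1.[Br-]
F3 | step 19 | (2E,4E,6E)-9-(TBSO-ring)-3,7-dimethylnona-2,4,6-trienal | CC1=C(CC/C(C)=C/C=C/C(C)=C/C=O)C(C)(C)C[C@H](O[Si](C)(C)C(C)(C)C)C1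
F4 | step 18 | S-[(2E,4E,6E)-9-(TBSO-ring)-3,7-dimethylnona-2,4,6-trien-8-yn-1-yl] ethanethioate | CC1=C(C#C/C(C)=C/C=C/C(C)=C/CSC(C)=O)C(C)(C)C[C@H](O[Si](C)(C)C(C)(C)C)C1
F5 | step 18 | (2E,4E,6E)-9-(TBSO-ring)-3,7-dimethylnona-2,4,6-trien-1-yl bromide | CC1=C(CC/C(C)=C/C=C/C(C)=C/CBr)C(C)(C)C[C@H](O[Si](C)(C)C(C)(C)C)C1
F6 | step 18 | unsymmetrical bis(C20-allyl) sulfide, 3,3'-bis-TBS ether | CC1=C(C#C/C(C)=C/C=C/C(C)=C/CSC/C=C(C)/C=C/C=C(\C)CCC2=C(C)C[C@@H](O[Si](C)(C)C(C)(C)C)CC2(C)C)C(C)(C)C[C@H](O[Si](C)(C)C(C)(C)C)C1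
F7 | step 11 | (3E)-4-(TBSO-ring)but-3-en-2-one | CC1=C(/C=C/C(C)=O)C(C)(C)C[C@H](O[Si](C)(C)C(C)(C)C)C1
F8 | step 11 | 4-(TBSO-ring)butan-2-one | CC1=C(CCC(C)=O)C(C)(C)C[C@H](O[Si](C)(C)C(C)(C)C)C1
F9 | step 11 | 4-(TBSO-ring)but-1-en-2-yl diethyl phosphate | CC1=C(CCC(=C)OP(=O)(OCC)OCC)C(C)(C)C[C@H](O[Si](C)(C)C(C)(C)C)C1
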